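Remark on the chemistry: allyl 2-oxocyclohexane-1-carboxylate (1) is taken as a catalogue β-keto ester (otherwise one step from cyclohexanone and diallyl carbonate).

## Structural features

- The target is a germacranolide: a ten-membered carbocycle trans-fused at C7–C8 to an α-methylidene-γ-butyrolactone. Locants used throughout: C1–C3 are the three CH2 groups, C4 the methylated epoxide carbon (methyl C15), C5 the epoxide CH, C6 the CH carrying the (E)-2-methylbut-2-enoate (tiglate), C7 the ring-fusion CH bonded to C11, C8 the lactone O–CH, C9 the CH(OH), C10 the CH(CH3) (methyl C14); C12 is the lactone carbonyl and C13 the exocyclic CH2.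
- In these locants the target is 4R,5R,6R,7S,8S,9R,10R.
- Seven contiguous stereocentres (C4–C10) sit on one arc of the ring, closed by the unfunctionalised C1–C3 chain. With the ring drawn flat, O6, O8, O9 and C14 lie on one face and C11 on the other, so C6/C7/C8 are all-trans. The epoxide is trans (an E-alkene in disguise) and erythro to the C6 oxygen.
- Fragile groups: the α-methylidene lactone (conjugate addition, hydride), the trisubstituted epoxide (acid, transannular opening), and the tiglate and lactone esters (base, acyl migration to the neighbouring hydroxyls).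
- The real difficulty is the medium ring itself together with control of seven stereocentres on a conformationally mobile ring.
- Feature exploited: C9 (a carbinol, hence a latent ketone) and the latent E-alkene C4=C5 stand in the 1,5-relationship of a cyclodec-5-enone, and the C6–C7 bond between them joins two stereocentres. This is the retron of an anionic oxy-Cope ring expansion in which C4–C9 is a bond of a six-membered ring (C9, C10, C1, C2, C3, C4).

## Logic of the disconnections

30 ⇒ 27. The lactone C12–O8 bond is cut and C12 is lowered to the primary allylic alcohol. The conjugate acceptor is the most reactive group and is best made last, so no earlier step (hydride, organolithium, base) meets it. Demand: the oxidant must touch only the allylic C12–OH of 27, and the aldehyde must be captured by O8 (five-membered lactol) and not by O9.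

27 ⇒ 26 ⇒ 25. The three O–Si bonds and then the O6–acyl bond are cut. This leaves one free hydroxyl (O6) in 25, so the acylation needs no selectivity. Demand: desilylation of 26 must spare epoxide and ester.

25 ⇒ 24. Both C–O bonds of the epoxide are cut to the E-alkene C4=C5 next to the free C6–OH. Two stereocentres are thereby traced back to an alkene geometry and to C6. Demand: oxygen must arrive erythro to O6, on the face that the ring exposes only when C7 stands perpendicular to the alkene and O6 lies near its plane.

24 ⇒ 23 ⇒ 22 ⇒ 21. The O6–PMB group is restored, the two O–Si bonds at O8/O9 are cut, and the C9–H bond is cut (carbinol to ketone). C9 becomes the carbonyl that the key step delivers. Demand: hydride must add anti to O8 (8,9-erythro), which calls for a free, chelating C8–OH in 21.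

21 ⇒ 18 (key). The C6–C7 bond and the C8–O bond are cut and the C4–C9 bond is re-formed. The ten-membered ring with C6, C7, C8, the E-alkene and the C9 carbonyl collapses to a cyclohexanol whose only lasting stereocentre is C10. Demand: a chair transition state with both alkenyl groups equatorial and both alkenes E, and hydroxylation of the resulting enolate on its outer face only.

18 ⇒ 12 + 16 (through 17). The C8–C9 bond is cut to a ketone and an alkenyl anion. Demand: the nucleophile must add trans to the alkenyl group already on C4.

12 ⇒ 11 ⇒ 10. The C6–O bond of the enol ether and then the C5=C6 bond are cut back to an aldehyde at C5. Demand: E geometry at both stages, and no epimerisation at C10.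

10 ⇒ 8 ⇒ 7. The formyl carbon C5 is traced to an allyl group by alkene migration and cleavage, because allyl is what the catalytic quaternary-centre chemistry delivers.

7 ⇒ 6 ⇒ 4 ⇒ 3. The C10–C14 bond is cut. The two C4 substituents are too similar in size to direct this methylation, so the forward step needs auxiliary control.

3 ⇒ 2 ⇒ 1. The C4–allyl bond, then the C4–CH3 bond, are cut. C4 is the one stereocentre set by catalysis; it is later destroyed and relays its information to C6, C7 and C8.

16 ⇒ 14 + 15, and 14 ⇒ 13. The C7–C11 bond is cut to a 2-bromoallyl ether and a 1,2-distannylethene, both one step or less from catalogue materials.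

## Other disconnections considered

Alternative 1: Cut C7–C8 and the lactone C12–O8 bond. The forward key step is an intramolecular Nozaki–Hiyama–Kishi-type allylation (CrCl2) of the aldehyde of seco compound A1 by its (Z)-2-(bromomethyl)enoate, followed by lactonisation; this is the first plan that comes to mind for an α-methylidene lactone on a medium ring. The chosen plan is preferred on three grounds:
- A1 must already carry five stereocentres (C4, C5, C6, C9, C10), set one by one along a twelve-atom chain.
- Closing a ten-membered ring by C–C bond formation pays the full entropic and transannular cost at high dilution.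
- The C7/C8 outcome would rest on a macrocyclic transition state that is hard to predict, whereas the ring expansion goes through a six-membered chair.

Alternative 2: Cut C2–C3. The forward key step is ring-closing metathesis of lactone diene A2 to cyclodecene A3, then hydrogenation of the new C2=C3 alkene. The chosen plan is preferred because:
- All seven stereocentres and the lactone must be assembled before the ring exists.
- Ten-membered carbocycles are poor metathesis products (oligomers compete), and the vinyl epoxide and exocyclic methylidene of A2 are competing sites.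
- Hydrogenation of A3 must spare the α-methylidene lactone and the tiglate, a chemoselectivity problem that the chosen route never meets.

Alternative 3: Cut C4–C9 within a bicycle that already contains the C6–C7 bond. The forward key step is a Grob (Wharton) fragmentation of trans-decalin A4, with the C9 alkoxide and the equatorial C5 mesylate anti-periplanar to C4–C9. This is also a ring expansion and would give the same kind of E-cyclodecenone as 21. The chosen plan is preferred because:
- A4 needs six contiguous stereocentres, two of them quaternary ring-fusion carbons, on a fully substituted cyclohexane.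
- The C6–C7 bond and the C5–C8 array must be made by separate steps; the oxy-Cope makes that bond, both its stereocentres and the C8 oxygen in one operation from a cyclohexanol such as 18, so it is shorter.

Key step: step 13

## Route

Step 1
Reactants: 1 allyl 2-oxocyclohexane-1-carboxylate
Product: 2 allyl 1-methyl-2-oxocyclohexane-1-carboxylate (racemic)
Conditions: K2CO3, MeI, acetone, reflux
Reagents that add atoms: iodomethane, CI
Why: C-Alkylation of the stabilised β-keto ester enolate; the quaternary carbon may be racemic because step 2 passes through an achiral enolate.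

Step 2
Reactants: 2 allyl 1-methyl-2-oxocyclohexane-1-carboxylate
Product: 3 (R)-2-allyl-2-methylcyclohexan-1-one
Conditions: Pd2(dba)3 (2.5 mol %), (R)-t-Bu-PHOX [(R)-4-tert-butyl-2-(2-diphenylphosphinophenyl)-4,5-dihydrooxazole] (6 mol %), THF, 25 °C
Reagents that add atoms: none
Why: Decarboxylative asymmetric Tsuji allylation: zerovalent palladium ionises the allyl ester, CO2 is lost, and the palladium enolate and allyl ligand join within the chiral P,N-ligand sphere to set the quaternary centre (future C4); the R ligand is the mirror image of the ligand that gives the S ketone.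

Step 3
Reactants: 3 (R)-2-allyl-2-methylcyclohexan-1-one
Product: 4 SAMP hydrazone of 3 (amino nitrogen on the CH2 side of the C=N bond)
Conditions: SAMP (1.2 equiv), p-TsOH (cat.), cyclohexane, reflux, water separator
Reagents that add atoms: (S)-1-amino-2-(methoxymethyl)pyrrolidine (SAMP), COC[C@@H]1CCCN1N
Why: Hydrazone condensation; the amino group settles away from the quaternary carbon, which is the geometry needed for deprotonation at the CH2 carbon.

Step 4
Reactants: 4 SAMP hydrazone of 3
Product: 6 SAMP hydrazone of (2R,6R)-2-allyl-2,6-dimethylcyclohexan-1-one, via lithium azaenolate 5 (not isolated)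
Conditions: LDA, THF, 0 °C; then MeI, −100 °C → rt
Reagents that add atoms: iodomethane, CI
Why: SAMP-hydrazone α-alkylation: the chelated azaenolate is methylated on the face fixed by the auxiliary, which in the cyclohexanone series gives the R α-methyl centre (future C10, trans to the ring methyl); the methyl and allyl groups on the other α-carbon are too alike to bias the ring, so the auxiliary decides.

Step 5
Reactants: 6 SAMP hydrazone of (2R,6R)-2-allyl-2,6-dimethylcyclohexan-1-one
Product: 7 (2R,6R)-2-allyl-2,6-dimethylcyclohexan-1-one
Conditions: saturated aqueous oxalic acid, Et2O, rt (two phases)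
Reagents that add atoms: water, O
Why: Mild two-phase hydrazone hydrolysis that should leave the epimerisable C6 centre untouched; the auxiliary is recovered from the aqueous phase.

Step 6
Reactants: 7 (2R,6R)-2-allyl-2,6-dimethylcyclohexan-1-one
Product: 8 (2R,6R)-2,6-dimethyl-2-[(1E)-prop-1-en-1-yl]cyclohexan-1-one
Conditions: RuHCl(CO)(PPh3)3 (5 mol %), toluene, 80 °C
Reagents that add atoms: none
Why: Ruthenium hydride alkene isomerisation (addition/β-hydride elimination) moves the double bond by one position and stops at the quaternary carbon; the medium is neutral.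

Step 7
Reactants: 8 (2R,6R)-2,6-dimethyl-2-[(1E)-prop-1-en-1-yl]cyclohexan-1-one
Product: 10 (1R,3R)-1,3-dimethyl-2-oxocyclohexane-1-carbaldehyde, via ozonide 9 (not isolated)
Conditions: O3, CH2Cl2, −78 °C; then PPh3, −78 °C → rt
Reagents that add atoms: ozone, [O-][O+]=O
Why: Ozonolysis with reductive work-up; the aldehyde carbon is the future C5 and cannot enolise because it sits on a quaternary carbon.

Step 8
Reactants: 10 (1R,3R)-1,3-dimethyl-2-oxocyclohexane-1-carbaldehyde
Product: 11 (2R,6R)-2-[(E)-2-iodoethenyl]-2,6-dimethylcyclohexan-1-one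
Conditions: CrCl2 (6 equiv), CHI3 (2 equiv), THF/1,4-dioxane, 0 °C → rt
Reagents that add atoms: iodoform, IC(I)I
Why: Takai olefination: the geminal dichromium reagent made from iodoform and divalent chromium adds to the aldehyde only (the hindered ketone is inert) and gives the E vinyl iodide.

Step 9
Reactants: 11 (2R,6R)-2-[(E)-2-iodoethenyl]-2,6-dimethylcyclohexan-1-one
Product: 12 (2R,6R)-2-{(E)-2-[(4-methoxybenzyl)oxy]ethenyl}-2,6-dimethylcyclohexan-1-one
Conditions: CuI (10 mol %), 3,4,7,8-tetramethyl-1,10-phenanthroline (20 mol %), 4-methoxybenzyl alcohol (2 equiv), Cs2CO3 (1.5 equiv), toluene, 80 °C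
Reagents that add atoms: (4-methoxyphenyl)methanol, COc1ccc(CO)cc1
Why: Ullmann-type copper-catalysed C–O coupling of a vinyl iodide with an alcohol, which keeps the alkene geometry; the insoluble carbonate in toluene is not expected to epimerise the hindered C6–H.

Step 10
Reactants: 13 2-bromoprop-2-en-1-ol
Product: 14 [(2-bromoprop-2-en-1-yl)oxy](tert-butyl)dimethylsilane
Conditions: TBSCl, imidazole, CH2Cl2, 0 °C → rt
Reagents that add atoms: tert-butyl(chloro)dimethylsilane, CC(C)(C)[Si](C)(C)Cl
Why: Standard silylation of a primary alcohol; the ether masks the future C12 oxygen.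

Step 11
Reactants: 14 [(2-bromoprop-2-en-1-yl)oxy](tert-butyl)dimethylsilane; 15 (E)-1,2-bis(tributylstannyl)ethene
Product: 16 tert-butyldimethyl{[(3E)-2-methylidene-4-(tributylstannyl)but-3-en-1-yl]oxy}silane
Conditions: Pd(PPh3)4 (5 mol %), toluene, 80 °C, 15 in twofold excess
Reagents that add atoms: none
Why: Stille mono-coupling of the vinyl bromide with one tin terminus; alkene geometry is retained and the excess of 15 suppresses double coupling.

Step 12
Reactants: 16 tert-butyldimethyl{[(3E)-2-methylidene-4-(tributylstannyl)but-3-en-1-yl]oxy}silane; 12 (2R,6R)-2-{(E)-2-[(4-methoxybenzyl)oxy]ethenyl}-2,6-dimethylcyclohexan-1-one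
Product: 18 (1S,2R,6R)-1-[(1E)-3-({[tert-butyl(dimethyl)silyl]oxy}methyl)buta-1,3-dien-1-yl]-2-{(E)-2-[(4-methoxybenzyl)oxy]ethenyl}-2,6-dimethylcyclohexan-1-ol, via dienyllithium 17 (not isolated)
Conditions: n-BuLi, THF, −78 °C; then 12, −78 °C; aqueous NH4Cl
Reagents that add atoms: none
Why: Tin–lithium exchange keeps the E geometry and the alkenyllithium adds 1,2 to the ketone, which sits in the chair with the C6 methyl and the C2 alkenyl group equatorial and the C2 methyl axial. Attack along the equatorial direction, the usual course for alkenyl- and alkynyllithiums with 2,2,6-trisubstituted cyclohexanones, puts the new dienyl group trans to the C2 alkenyl group and to the C6 methyl.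

Step 13
Reactants: 18 (1S,2R,6R)-1-[(1E)-3-({[tert-butyl(dimethyl)silyl]oxy}methyl)buta-1,3-dien-1-yl]-2-{(E)-2-[(4-methoxybenzyl)oxy]ethenyl}-2,6-dimethylcyclohexan-1-ol
Product: 21 (4E)-cyclodec-4-en-9-one (target locants) with 8-OH, 6-O-(4-methoxybenzyl), 4,10-dimethyl and 7-[3-(tert-butyldimethylsilyloxy)prop-1-en-2-yl]; C6/C7/C8/C10 configured as in 30, via potassium alkoxide 19 (not isolated), via potassium enolate 20 (not isolated)
Conditions: KH (1.5 equiv), 18-crown-6 (1.5 equiv), THF, 0 → 25 °C; then −78 °C, 2-(phenylsulfonyl)-3-phenyloxaziridine; aqueous NH4Cl at −78 °C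
Reagents that add atoms: 2-(benzenesulfonyl)-3-phenyloxaziridine, O=S(=O)(c1ccccc1)N1OC1c1ccccc1
Why: Anionic oxy-Cope ring expansion with in-flask enolate hydroxylation: the crown-separated potassium alkoxide 19 undergoes an anion-accelerated [3,3]-sigmatropic shift that breaks C4–C9 and forms C6–C7, and the regiodefined enolate 20 (C8=C9) is then oxidised by the N-sulfonyloxaziridine; the closest known type is the anionic oxy-Cope conversion of trans-1,2-dialkenylcyclohexanols into cyclodec-5-enones with electrophilic trapping of the enolate. The ten-membered ring is not closed end to end but arises by four-atom ring expansion through a six-membered chair transition state fused trans to the cyclohexane chair (both alkenyl groups equatorial, O− and C15 axial, C14 equatorial). Because both alkenes are E, the OPMB group on C6 and C11 on C7 are equatorial on that chair, so C6 and C7 emerge trans on the new ring with the target configuration; their absolute sense is relayed from C4 and C9 of 18, which are destroyed. The axial C15 and equatorial C3 on C4 give the E-C4=C5 alkene, and the equatorial C10 on C9 gives the enolate with oxygen cis to C7. In 20, allylic 1,3-strain against the enolate oxygen holds C7–H in the enolate plane, C6 sits on the transannular face, and the oxidant can reach only the outer face, which gives C8–O trans to C11 as the trans-lactone requires. The step needs chair over boat (secured by the trans-diequatorial dialkenyl arrangement, which has no 1,3-diaxial penalty with E alkenes), [3,3] over [1,3] shift or fragmentation (the usual preference of crown-separated potassium alkoxides), and C8 over C10 oxidation (the Cope forms only the C8 enolate, and −78 °C prevents proton transfer).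

Step 14
Reactants: 21 α-hydroxy ketone from step 13
Product: 22 8,9-diol (C9 ketone of 21 reduced to the 9R alcohol; C6–C10 as in 30)
Conditions: Zn(BH4)2, Et2O, −20 → 0 °C
Reagents that add atoms: none
Why: Chelation-controlled reduction of an α-hydroxy ketone: zinc bridges O8 and the carbonyl oxygen and hydride adds from the side of C8–H, anti to C7, giving the 8,9-erythro diol. The same face is the ring periphery (C7 and C1 both on the far side) and the face that 1,2-induction from C10 prefers (C10–H beside the trajectory, C14 eclipsing the carbonyl), so all three controls agree.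

Step 15
Reactants: 22 8,9-diol
Product: 23 8,9-bis(triethylsilyl) ether of 22
Conditions: TESOTf (2.5 equiv), 2,6-lutidine, CH2Cl2, −78 → 0 °C
Reagents that add atoms: triethylsilyl trifluoromethanesulfonate, CC[Si](CC)(CC)OS(=O)(=O)C(F)(F)F
Why: Silylation of both hindered secondary hydroxyls with the silyl triflate, so that only O6 is free for epoxidation and acylation and all silyl groups can leave together in step 19.

Step 16
Reactants: 23 8,9-bis(triethylsilyl) ether
Product: 24 C6 allylic alcohol (PMB removed; C6–C10 as in 30)
Conditions: DDQ, CH2Cl2/pH 7 buffer, 0 °C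
Reagents that add atoms: none
Why: Oxidative cleavage of the 4-methoxybenzyl ether by hydride abstraction and hydrolysis; silyl ethers and both alkenes are inert to DDQ in buffered medium.

Step 17
Reactants: 24 C6 allylic alcohol
Product: 25 (4R,5R)-epoxy alcohol (erythro to O6; all stereocentres as in 30)
Conditions: Ti(OiPr)4 (0.3 equiv), D-(−)-diisopropyl tartrate (0.36 equiv), t-BuOOH, 4 Å molecular sieves, CH2Cl2, −20 °C
Reagents that add atoms: tert-butyl hydroperoxide, CC(C)(C)OO
Why: Sharpless asymmetric epoxidation of a secondary allylic alcohol, which gives erythro epoxy alcohols because the titanium-bound C–O bond lies near the alkene plane with the carbinol substituent on the far face. That is the only arrangement the ring allows (C7 perpendicular to the alkene, on the transannular side), and for this C6 configuration D-(−)-tartrate is the matched, fast-reacting pairing that delivers oxygen to the 4R,5R face; the homoallylic 1,1-disubstituted alkene is not a substrate.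

Step 18
Reactants: 25 epoxy alcohol
Product: 26 C6 (E)-2-methylbut-2-enoate of 25
Conditions: (E)-2-methylbut-2-enoyl chloride, Et3N, DMAP (cat.), CH2Cl2, 0 °C → rt
Reagents that add atoms: (E)-2-methylbut-2-enoyl chloride (tigloyl chloride), C/C=C(\C)C(Cl)=O
Why: DMAP-catalysed acylation of the only free hydroxyl; the tiglate is the stable E isomer, so geometry is not at risk.

Step 19
Reactants: 26 tiglate
Product: 27 8,9,12-triol (all silyl groups removed; stereocentres as in 30)
Conditions: HF·pyridine, pyridine, THF, 0 °C → rt
Reagents that add atoms: none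
Why: Buffered fluoride desilylation removes the two triethylsilyl ethers and the primary allylic TBS ether without opening the epoxide or cleaving the ester.

Step 20
Reactants: 27 triol
Product: 30 target lactone (4R,5R,6R,7S,8S,9R,10R), via enal 28 (not isolated), via lactol 29 (not isolated)
Conditions: MnO2 (activated, excess), CH2Cl2, rt
Reagents that add atoms: none
Why: MnO2 oxidative lactonisation: only the allylic C12–OH is oxidised, the enal is captured by O8 as the five-membered lactol (favoured over the six-membered lactol through O9, which is flanked by the C10 methyl), and the allylic lactol is oxidised to the trans-fused α-methylidene lactone.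

## Compound list

1 | allyl 2-oxocyclohexane-1-carboxylate | C=CCOC(=O)C1CCCCC1=O | starting material
2 | allyl 1-methyl-2-oxocyclohexane-1-carboxylate (racemic) | C=CCOC(=O)C1(C)CCCCC1=O | intermediate
3 | (R)-2-allyl-2-methylcyclohexan-1-one | C=CC[C@@]1(C)CCCCC1=O | intermediate
4 | SAMP hydrazone of 3 | C=CC[C@@]1(C)CCCC/C1=N\N1CCC[C@H]1COC | intermediate
5 | lithium azaenolate of 4 | C=CC[C@@]1(C)CCCC=C1N([Li])N1CCC[C@H]1COC | intermediate
6 | SAMP hydrazone of (2R,6R)-2-allyl-2,6-dimethylcyclohexan-1-one | C=CC[C@@]1(C)CCC[C@@H](C)/C1=N\N1CCC[C@H]1COC | intermediate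
7 | (2R,6R)-2-allyl-2,6-dimethylcyclohexan-1-one | C=CC[C@@]1(C)CCC[C@@H](C)C1=O | intermediate
8 | (2R,6R)-2,6-dimethyl-2-[(1E)-prop-1-en-1-yl]cyclohexan-1-one | C/C=C/[C@@]1(C)CCC[C@@H](C)C1=O | intermediate
9 | secondary ozonide of 8 | CC1OOC(O1)[C@@]1(C)CCC[C@@H](C)C1=O | intermediate
10 | (1R,3R)-1,3-dimethyl-2-oxocyclohexane-1-carbaldehyde | O=C[C@@]1(C)CCC[C@@H](C)C1=O | intermediate
11 | (2R,6R)-2-[(E)-2-iodoethenyl]-2,6-dimethylcyclohexan-1-one | I/C=C/[C@@]1(C)CCC[C@@H](C)C1=O | intermediate
12 | (2R,6R)-2-{(E)-2-[(4-methoxybenzyl)oxy]ethenyl}-2,6-dimethylcyclohexan-1-one | COc1ccc(CO/C=C/[C@@]2(C)CCC[C@@H](C)C2=O)cc1 | intermediate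
13 | 2-bromoprop-2-en-1-ol | C=C(Br)CO | starting material
14 | [(2-bromoprop-2-en-1-yl)oxy](tert-butyl)dimethylsilane | C=C(Br)CO[Si](C)(C)C(C)(C)C | intermediate
15 | (E)-1,2-bis(tributylstannyl)ethene | CCCC[Sn](CCCC)(CCCC)/C=C/[Sn](CCCC)(CCCC)CCCC | starting material
16 | tert-butyldimethyl{[(3E)-2-methylidene-4-(tributylstannyl)but-3-en-1-yl]oxy}silane | CCCC[Sn](CCCC)(CCCC)/C=C/C(=C)CO[Si](C)(C)C(C)(C)C | intermediate
17 | (E)-dienyllithium from 16 | [Li]/C=C/C(=C)CO[Si](C)(C)C(C)(C)C | intermediate
18 | (1S,2R,6R)-1-[(1E)-3-({[tert-butyl(dimethyl)silyl]oxy}methyl)buta-1,3-dien-1-yl]-2-{(E)-2-[(4-methoxybenzyl)oxy]ethenyl}-2,6-dimethylcyclohexan-1-ol | COc1ccc(CO/C=C/[C@@]2(C)CCC[C@@H](C)[C@]2(O)/C=C/C(=C)CO[Si](C)(C)C(C)(C)C)cc1 | intermediate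
19 | potassium alkoxide of 18 | COc1ccc(CO/C=C/[C@@]2(C)CCC[C@@H](C)[C@]2([O-])/C=C/C(=C)CO[Si](C)(C)C(C)(C)C)cc1.[K+] | intermediate
20 | potassium enolate (C8=C9, O cis to C7) of the ring-expanded ketone | C=C(CO[Si](C)(C)C(C)(C)C)[C@H]1/C=C(\[O-])[C@H](C)CCC/C(C)=C/[C@@H]1OCc1ccc(OC)cc1.[K+] | intermediate
21 | 8-hydroxy-9-oxo cyclodec-4-ene with 6-OPMB, 7-[3-(TBSO)prop-1-en-2-yl], 4,10-dimethyl (target locants; C6, C7, C8, C10 as in 30) | C=C(CO[Si](C)(C)C(C)(C)C)[C@H]1[C@H](O)C(=O)[C@H](C)CCC/C(C)=C/[C@@H]1OCc1ccc(OC)cc1 | intermediate
22 | 8,9-diol from 21 (9R) | C=C(CO[Si](C)(C)C(C)(C)C)[C@H]1[C@H](O)[C@H](O)[C@H](C)CCC/C(C)=C/[C@@H]1OCc1ccc(OC)cc1 | intermediate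
23 | 8,9-bis(triethylsilyl) ether of 22 | C=C(CO[Si](C)(C)C(C)(C)C)[C@H]1[C@H](O[Si](CC)(CC)CC)[C@H](O[Si](CC)(CC)CC)[C@H](C)CCC/C(C)=C/[C@@H]1OCc1ccc(OC)cc1 | intermediate
24 | C6 allylic alcohol (PMB removed from 23) | C=C(CO[Si](C)(C)C(C)(C)C)[C@H]1[C@H](O[Si](CC)(CC)CC)[C@H](O[Si](CC)(CC)CC)[C@H](C)CCC/C(C)=C/[C@@H]1O | intermediate
25 | (4R,5R)-epoxy alcohol from 24 | C=C(CO[Si](C)(C)C(C)(C)C)[C@H]1[C@H](O[Si](CC)(CC)CC)[C@H](O[Si](CC)(CC)CC)[C@H](C)CCC[C@@]2(C)O[C@@H]2[C@@H]1O | intermediate
26 | C6 tiglate of 25 | C=C(CO[Si](C)(C)C(C)(C)C)[C@H]1[C@H](O[Si](CC)(CC)CC)[C@H](O[Si](CC)(CC)CC)[C@H](C)CCC[C@@]2(C)O[C@@H]2[C@@H]1OC(=O)/C(C)=C/C | intermediate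
27 | 8,9,12-triol (desilylated 26) | C=C(CO)[C@H]1[C@H](O)[C@H](O)[C@H](C)CCC[C@@]2(C)O[C@@H]2[C@@H]1OC(=O)/C(C)=C/C | intermediate
28 | C12 enal from 27 | C=C(C=O)[C@H]1[C@H](O)[C@H](O)[C@H](C)CCC[C@@]2(C)O[C@@H]2[C@@H]1OC(=O)/C(C)=C/C | intermediate
29 | C12 lactol (O8–C12) | C=C1C(O)O[C@@H]2[C@H](O)[C@H](C)CCC[C@@]3(C)O[C@@H]3[C@H](OC(=O)/C(C)=C/C)[C@@H]12 | intermediate
30 | target, CNP0165329.2 (4R,5R,6R,7S,8S,9R,10R in the locants used here) | C=C1C(=O)O[C@@H]2[C@H](O)[C@H](C)CCC[C@@]3(C)O[C@@H]3[C@H](OC(=O)/C(C)=C/C)[C@@H]12 | target

## Step count and least certain steps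

Total step count: 20. Longest linear sequence: 18 (steps 1–9 and 12–20).

Step 13 (key step).
- What may go wrong: rearrangement through a boat-like transition state, a competing [1,3] shift or fragmentation of the alkoxide, or loss of facial control and proton transfer between the two enolates during hydroxylation. The chair has to accommodate a quaternary carbon and two substituted termini, and the outer face of the enolate is partly screened by C11.
- Fallback (from 18, back at 21): run the rearrangement without base as a neutral oxy-Cope (o-dichlorobenzene, sealed tube, about 200 °C), where enol-to-ketone tautomerism makes it irreversible, and isolate the 8-unsubstituted cyclodecenone F1. Then deprotonate kinetically at the C8 methylene (KN(SiMe3)2, THF, −78 °C; the methyl-bearing C10 methine is slower) and hydroxylate with the same oxaziridine to reach 21.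

Step 17.
- What may go wrong: slow or poorly face-selective oxygen transfer, because the matched titanium–tartrate transition state places the C6–O bond near the alkene plane, syn to the C4 methyl (allylic 1,3-strain), on a hindered medium-ring alcohol.
- Fallback (from 24, back at 25): oxidise with MnO2 to the C6 enone F2. Reduce with NaBH4/CeCl3 (Luche conditions; hydride anti to C8, expected to give the C6 epimer) to the epimeric allylic alcohol F3. Epoxidise with VO(acac)2/t-BuOOH, where substrate control (C6–H in the alkene plane, hydroxyl on the exposed face) should give the threo epoxy alcohol F4 with the 4R,5R epoxide. Oxidise with the periodinane DMP (1,1,1-triacetoxy-1,1-dihydro-1,2-benziodoxol-3(1H)-one) to the epoxy ketone F5. Reduce with Zn(BH4)2 under chelation by the epoxide oxygen, which is erythro-selective, to return to 25.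

Step 12.
- What may go wrong: enolisation of the hindered ketone by the alkenyllithium, or approach from the axial direction giving the cis-dialkenyl carbinol, which cannot reach the chair of step 13.
- Fallback (from 14 and 12, back at 18): Sonogashira coupling of 14 with ethynyltrimethylsilane (PdCl2(PPh3)2, CuI, Et3N) gives the silylated enyne F6, and K2CO3/MeOH gives the terminal enyne F7. Lithiation (n-BuLi) and addition to 12 gives the propargylic alcohol F8; slim acetylides add cleanly to 2,2,6-trisubstituted cyclohexanones trans to the 6-methyl group. Hydroxyl-directed trans-hydroalumination with NaAlH2(OCH2CH2OCH3)2 (Red-Al, THF) then gives the E-dienyl carbinol 18.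

Step 9.
- What may go wrong: base-mediated epimerisation at C6 of the ketone (the trans-dimethyl isomer is probably the less stable one) or dehydrohalogenation of the vinyl iodide at 80 °C.
- Fallback (from 10, back at 12): olefinate 10 with Cl2CHB(pin)/CrCl2/LiI (boron variant of the Takai reaction, THF, rt) to the E-alkenylboronate F9. Couple F9 with 4-methoxybenzyl alcohol under Chan–Lam conditions (Cu(OAc)2, Et3N, 4 Å molecular sieves, CH2Cl2, rt, air), which needs neither heat nor carbonate, to give 12.

## Further compounds

F1 | step 13 | 8-unsubstituted cyclodecenone (21 without the C8 hydroxyl; C6, C7, C10 as in 30) | C=C(CO[Si](C)(C)C(C)(C)C)[C@H]1CC(=O)[C@H](C)CCC/C(C)=C/[C@@H]1OCc1ccc(OC)cc1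
F2 | step 17 | C6 enone from 24 | C=C(CO[Si](C)(C)C(C)(C)C)[C@H]1[C@H](O[Si](CC)(CC)CC)[C@H](O[Si](CC)(CC)CC)[C@H](C)CCC/C(C)=C/C1=O
F3 | step 17 | C6 epimer of 24 | C=C(CO[Si](C)(C)C(C)(C)C)[C@H]1[C@H](O[Si](CC)(CC)CC)[C@H](O[Si](CC)(CC)CC)[C@H](C)CCC/C(C)=C/[C@H]1O
F4 | step 17 | C6 epimer of 25 (threo epoxy alcohol, 4R,5R epoxide) | C=C(CO[Si](C)(C)C(C)(C)C)[C@H]1[C@H](O[Si](CC)(CC)CC)[C@H](O[Si](CC)(CC)CC)[C@H](C)CCC[C@@]2(C)O[C@@H]2[C@H]1O
F5 | step 17 | C6 ketone of 25 (epoxy ketone) | C=C(CO[Si](C)(C)C(C)(C)C)[C@H]1[C@H](O[Si](CC)(CC)CC)[C@H](O[Si](CC)(CC)CC)[C@H](C)CCC[C@@]2(C)O[C@@H]2C1=O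
F6 | step 12 | tert-butyldimethyl{[2-methylidene-4-(trimethylsilyl)but-3-yn-1-yl]oxy}silane | C=C(C#C[Si](C)(C)C)CO[Si](C)(C)C(C)(C)C
F7 | step 12 | tert-butyl[(2-methylidenebut-3-yn-1-yl)oxy]dimethylsilane | C=C(C#C)CO[Si](C)(C)C(C)(C)C
F8 | step 12 | propargylic alcohol (alkyne analogue of 18) | COc1ccc(CO/C=C/[C@@]2(C)CCC[C@@H](C)[C@]2(O)C#CC(=C)CO[Si](C)(C)C(C)(C)C)cc1
F9 | step 9 | (2R,6R)-2,6-dimethyl-2-[(E)-2-(4,4,5,5-tetramethyl-1,3,2-dioxaborolan-2-yl)ethenyl]cyclohexan-1-one | CC1(C)OB(/C=C/[C@@]2(C)CCC[C@@H](C)C2=O)OC1(C)C
A1 | alternative 1 | seco aldehyde: methyl (Z)-2-(bromomethyl)enoate carrying C6–OPMB, the 4R,5R epoxide, C10 methyl, C9–OTBS and the C8 aldehyde | COC(=O)/C(CBr)=C/[C@@H](OCc1ccc(OC)cc1)[C@H]1O[C@]1(C)CCC[C@@H](C)[C@@H](O[Si](C)(C)C(C)(C)C)C=O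
A2 | alternative 2 | lactone diene (target opened at C2–C3, both ends as terminal alkenes) | C=CC[C@@H](C)[C@@H](O)[C@H]1OC(=O)C(=C)[C@@H]1[C@@H](OC(=O)/C(C)=C/C)[C@H]1O[C@]1(C)C=C
A3 | alternative 2 | 2,3-didehydro target (metathesis product) | C=C1C(=O)O[C@@H]2[C@H](O)[C@H](C)CC=C[C@@]3(C)O[C@@H]3[C@H](OC(=O)/C(C)=C/C)[C@@H]12
A4 | alternative 3 | all-equatorial trans-decalin: C9 tertiary alcohol, C4 angular methyl, C5 mesylate, C6–OPMB, C7 3-(TBSO)prop-1-en-2-yl, C8–OTBS, C10 methyl | C[C@@H]1CCC[C@]2(C)[C@@H](OS(C)(=O)=O)[C@H](OCc3ccc(OC)cc3)[C@@H](C(=C)CO[Si](C)(C)C(C)(C)C)[C@H](O[Si](C)(C)C(C)(C)C)[C@@]12O
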